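The runs were generated by integration from invented constants; noise was put on by code.

We have decided to stake the larch flask on one time read from the alder curve, and the argument for it comes from the runs themselves.

all flasks: catalyst 0.00500 M
- alder: starting material 0.250 M; reagent 0.275 M
- cedar: starting material 0.500 M; reagent 0.275 M
- birch: starting material 0.250 M; reagent 0.410 M
- larch: starting material 0.250 M; reagent 0.670 M; time 40 min

| run | time / min | [target] / M |
|---|---|---|
| alder run | 8.0 | 0.052 |
| alder run | 16 | 0.103 |
| alder run | 24 | 0.143 |
| alder run | 32 | 0.180 |
| alder run | 40 | 0.196 |
| cedar run | 8.0 | 0.083 |
| cedar run | 16 | 0.157 |
| cedar run | 24 | 0.226 |
| cedar run | 32 | 0.264 |
| cedar run | 40 | 0.276 |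
| birch run | 8.0 | 0.053 |
| birch run | 16 | 0.111 |
| birch run | 24 | 0.148 |
| birch run | 32 | 0.180 |
| birch run | 40 | 0.201 |

(readings scatter by 0.004 M)

* the exponent of [reagent] in the starting rate at the charge of the alder run (at the point where two percent of the starting material have become target)
* the exponent of [starting material] in the starting rate at the charge of the alder run (at the point where two percent of the starting material have become target) (one fixed amount of target, the same in the runs compared)
* target in the larch run at 40 min, as a share of the starting material charged
* which of these the readings show (the catalyst rests as a dimer / the substrate pairs with itself / the catalyst wakes slowly / nothing beyond the main steps / the second partner is lost by itself / an uncatalysed path runs beside)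

- Overall: starting material + reagent -> target, with catalyst as catalyst.
- Constant volume, constant temperature.
- The analysis sees a species whether free or bound.
- "The second partner" is reagent.
- An order is taken over about fifteen percent of the charge, up and down.

Two observations seem not to go together. At 32 min the alder run reads 0.180 M and the birch run 0.180 M, although alder has 0.0950 M of reagent left and birch 0.230 M, so reagent seems not to matter. Yet the cedar run ends at 0.276 M, on its reagent charge of 0.275 M, so reagent seems to matter entirely. Both stand. The cedar charge holds less reagent than starting material, which makes reagent cedar's limiting reagent: it bounds how far that flask goes, whereas alder and birch were compared at 32 min with 0.0950 M of reagent or more left in each.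

So we freeze c(reagent) out of the rate; the 24 min readings of birch and alder give an order of about 0.0861. Going from alder to cedar, with 0.500 M against 0.250 M of starting material, the 8.0 min reading rises by a factor of 1.60. That single noisy pair gives an order of 0.675, and as a working order we round it down to 0.5, which a starting material paired with itself can give.

At that order the root of c(starting material) falls in a straight line, and the alder reading of 0.143 M at 24 min puts its zero at 69.4 min. We call this the clearing time, the time in which that line reaches zero while reagent lasts; it grows with the root of the charge. The larch flask has alder's starting material and 0.670 M of reagent, so it keeps this time, and at 40 min we reckon a converted share of 82.0%.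

The forecast gives orders of 0.05 in reagent and 0.6 in starting material, the second higher than our working order, a share of 82% and the verdict that the substrate pairs with itself, which it pictures as “a self-paired reservoir”.

The larch flask gives 81.5%, the orders at the alder charge are 0.048 and 0.60, and the readings show that the substrate pairs with itself.

    catalyst + starting material → catalyst-substrate complex (17.28 M⁻¹ min⁻¹)
    catalyst-substrate complex + reagent → target + catalyst (124.2 M⁻¹ min⁻¹)
    2 starting material ⇌ idle substrate dimer, settled at all times (8.950 M⁻¹)

Where the same amount of target has been made, the birch rate over the alder rate stands at 1.0, with 1.49 times the reagent. Scaled by the root of the charge, the clearing time of 69.4 min becomes 98.2 min for the cedar run, which puts target at half of cedar's starting material at 28.8 min. The cedar run reaches that point at 28.8 min.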